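In a one-step world, substrate simply passes into target and stops at 11 parts target to one of substrate. A 0.40 M charge would then hold 0.367 M of target, far more than the 39 mM that stays dissolved. These flasks also have side roads and crystals, so I solve the start and the end and join them.

| setting | north-west | south-west | south |
|---|---|---|---|
| substrate | 0.40 M | 0.80 M | 1.5 M |
| time | 20 min | 20 min | 20 min |

- [target] (only what is free in solution) at the end for north-west, south-west, south, in this order
- how the row runs (rises all the way / rises, then falls / hardly changes / falls, then rises / falls all the way)

- a species is counted by the substrate in it: one self-condensation product counts as two
- amounts and yields of target count crystals too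
- a doubled species enters its step squared and goes two at a time
- given per volume of solution although it is solid: crystals
- the concentration of target that is asked is that of its free form alone
- "hardly changes" means that all values lie within two and a half points (for a concentration: within two and a half percent of the largest)
- run time (north-west): 20 min

    substrate ⇌ target (K1 = 11, k1 = 0.013 s⁻¹)
    substrate ⇌ isomer of the product (K2 = 2.1, k2 = 0.0077 s⁻¹)
    2 substrate → self-condensation product (k3 = 0.0038 M⁻¹ s⁻¹)
    crystals ⇌ target, rate k4*(cs4 - [target]) while solid is left; crystals form when [target] > cs4 (cs4 = 39 mM, k4 = 0.072 s⁻¹)

In the first instants of north-west, substrate makes target at 5.20 mM s⁻¹. So in north-west c(target) passes solubility after about 7.50 s, sooner than the 0.89 min forward half-life of substrate by that step. At that start north-west's substrate also feeds the isomer, at 1.7 parts to target for one to isomer, forward rates taken alone.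

In the middle of north-west, crystals take up excess target in about 13.9 s, faster than the 0.815 min relaxation of substrate and target. Free target therefore sits in a quasi-steady state, where what arrives leaves as crystals. Arrival stops when substrate stands at a floor, solubility over K1, or 3.55 mM. This gives my rule, for as long as crystals stand in the flask: c(target) is solubility plus an overhang, and the overhang is the substrate above the floor times the gain, the forward constant of target formation over the crystal coefficient, 0.181.

At the end, the store is the isomer above its balance with the floor. I send 37.2% of the charge there and let it drain slowly, which leaves a fraction 0.0631 of it by 20 min. Substrate stands above its floor at 0.177 of that remaining store. So I reckon 0.416% of the charge as substrate above the floor. I leave self-condensation out, although at the start of south it runs at 0.0114 s⁻¹ per substrate against 0.0207 s⁻¹ for the other two steps, so my south figure is rough. My row is 39.3 mM, 39.6 mM and 40.1 mM.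

The forecast is slightly higher: 0.0394 M, 0.0398 M and 0.0402 M, and its shape is "hardly changes". It says, “The spread is about 2% of the largest value”.

The simulation gives 0.0394 M, 0.0397 M and 0.0402 M; the row hardly changes, as forecast. Take away the limit of solubility and south ends at 0.863 M instead of 0.0402 M. With the limit in place, south ends with 71.9% of its charge as crystals, out of 74.6% as target. North-west ends with 1.40% of its charge as substrate, 5.60 mM, and the gain turns the part above the floor into an overhang of 0.371 mM. South ends with 0.682%, 10.2 mM, for an overhang of 1.21 mM and a free target of 40.2 mM.

Its constants belong to no real substance, and the outcome is calculated.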